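**Assumption:** the target has no stereocentre and no configurationally stable axis, so "single enantiomer" is taken to mean the one achiral compound drawn.

## Retrosynthetic overview

1. Target ⇒ its tris(benzyl ether); ring D (4-hydroxy-2-pyranone) ⇒ thermal acylketene lactonisation of a keto-dioxinone.
2. Keto-dioxinone ⇒ crossed Claisen condensation of a flavone-acetic acid (as acyl imidazole) with the lithium dienolate of 2,2,6-trimethyl-4H-1,3-dioxin-4-one.
3. Ring C (chromone) ⇒ iodine/DMSO oxidative cyclisation of a 2'-hydroxychalcone.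
4. Key C–C bond (chalcone Cα–Cβ, later chromone C3–C2) ⇒ intermolecular Claisen–Schmidt aldol condensation of a ring A acetophenone (from orcinol) with a ring B aldehyde (from methyl 3,5-dihydroxyphenylacetate).
5. Ring order: rings A and B come as arenes → ring C → ring D; global debenzylation last.

## Route

Step 1
Reactants: 1 orcinol (5-methylbenzene-1,3-diol)
Product: 3 1-(2,4-dihydroxy-6-methylphenyl)ethan-1-one, via ketiminium chloride 2 (not isolated)
Conditions: MeCN (1.2 equiv), ZnCl2 (0.3 equiv), HCl (g), Et2O, 0 °C → rt, 16 h; then H2O, reflux, 1 h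
Reagents that add atoms: acetonitrile CC#N (acetyl carbons); water O (carbonyl oxygen); hydrogen chloride Cl (chloride of 2 only)
Why: Houben–Hoesch acylation, in which the nitrilium electrophile attacks C4 of orcinol (ortho to one hydroxyl, para to the other, less hindered than C2 between the two hydroxyls) and the precipitated ketiminium salt is hydrolysed to the ketone.

Step 2
Reactants: 3 1-(2,4-dihydroxy-6-methylphenyl)ethan-1-one
Product: 4 1-[4-(benzyloxy)-2-hydroxy-6-methylphenyl]ethan-1-one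
Conditions: BnBr (1.05 equiv), K2CO3 (1.2 equiv), acetone, reflux, 6 h
Reagents that add atoms: benzyl bromide BrCc1ccccc1
Why: Williamson etherification that is selective for the 4-hydroxyl because the 2-hydroxyl is hydrogen-bonded to the ketone and far less nucleophilic.

Step 3
Reactants: 5 methyl 2-(3,5-dihydroxyphenyl)acetate
Product: 6 methyl 2-[3,5-bis(benzyloxy)phenyl]acetate
Conditions: BnBr (2.2 equiv), K2CO3 (2.5 equiv), DMF, rt → 50 °C, 12 h
Reagents that add atoms: benzyl bromide BrCc1ccccc1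
Why: Williamson etherification in which K2CO3 deprotonates only the phenols and leaves the ester α-CH2 untouched.

Step 4
Reactants: 6 methyl 2-[3,5-bis(benzyloxy)phenyl]acetate
Product: 8 methyl 2-[3,5-bis(benzyloxy)-2-formylphenyl]acetate, via aryl iminium salt 7 (not isolated)
Conditions: POCl3 (1.5 equiv), DMF, 0 °C → 60 °C, 4 h; then ice-H2O, rt
Reagents that add atoms: N,N-dimethylformamide CN(C)C=O (formyl carbon); water O (aldehyde oxygen); phosphoryl chloride O=P(Cl)(Cl)Cl (counter-ion of 7 only)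
Why: Vilsmeier–Haack formylation at the ring position para to one benzyloxy group and ortho to the other, which is favoured over the more hindered position between the two benzyloxy groups, while the ester α-CH2 is inert under these conditions.

Step 5
Reactants: 8 methyl 2-[3,5-bis(benzyloxy)-2-formylphenyl]acetate; 4 1-[4-(benzyloxy)-2-hydroxy-6-methylphenyl]ethan-1-one
Product: 11 2-{3,5-bis(benzyloxy)-2-[(1E)-3-[4-(benzyloxy)-2-hydroxy-6-methylphenyl]-3-oxoprop-1-en-1-yl]phenyl}acetic acid (chalcone acid), via potassium carboxylate 9 (not isolated), via aldol adduct 10 (not isolated)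
Conditions: 8, KOH (50% aq, 15 equiv), EtOH/THF, 0 °C → rt, 1 h; then 4, rt, 48–72 h; then 2 M HCl to pH 2
Reagents that add atoms: potassium hydroxide [K+].[OH-] (one carboxyl oxygen; potassium of 9 and 10)
Why: Intermolecular Claisen–Schmidt aldol condensation in which the ester is saponified first so the side chain is an inert carboxylate, the ketone enolate adds to the non-enolisable aldehyde, and E1cB dehydration gives the thermodynamic E-enone that joins rings A and B.

Step 6
Reactants: 11 chalcone acid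
Product: 12 methyl 2-{3,5-bis(benzyloxy)-2-[(1E)-3-[4-(benzyloxy)-2-hydroxy-6-methylphenyl]-3-oxoprop-1-en-1-yl]phenyl}acetate
Conditions: MeI (1.2 equiv), KHCO3 (1.5 equiv), DMF, rt, 12 h
Reagents that add atoms: iodomethane CI
Why: SN2 O-alkylation of the carboxylate only (bicarbonate does not ionise the hydrogen-bonded phenol), which masks the free arylacetic acid that could undergo oxidative decarboxylation under the iodine/DMSO conditions of the next step.

Step 7
Reactants: 12 chalcone methyl ester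
Product: 14 methyl 2-{3,5-bis(benzyloxy)-2-[7-(benzyloxy)-5-methyl-4-oxo-4H-chromen-2-yl]phenyl}acetate, via flavanone ester 13 (not isolated)
Conditions: I2 (10 mol %), DMSO, 130 °C, 2 h
Reagents that add atoms: none
Why: Iodine-catalysed oxidative cyclisation of a 2'-hydroxychalcone (intramolecular oxa-Michael addition, α-iodination and loss of HI, with DMSO as terminal oxidant), which is regiochemically unambiguous because only ring A carries a free phenol.

Step 8
Reactants: 14 flavone methyl ester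
Product: 15 2-{3,5-bis(benzyloxy)-2-[7-(benzyloxy)-5-methyl-4-oxo-4H-chromen-2-yl]phenyl}acetic acid
Conditions: LiOH·H2O (3 equiv), THF/H2O 3:1, rt, 3 h; then 1 M HCl
Reagents that add atoms: lithium hydroxide [Li+].[OH-] (one carboxyl oxygen)
Why: Ester saponification (acyl-oxygen cleavage) under cold dilute hydroxide, to which the hindered 2-arylchromone and the benzyl ethers are stable.

Step 9
Reactants: 15 flavone acetic acid; 16 2,2,6-trimethyl-4H-1,3-dioxin-4-one
Product: 19 6-(3-{3,5-bis(benzyloxy)-2-[7-(benzyloxy)-5-methyl-4-oxo-4H-chromen-2-yl]phenyl}-2-oxopropyl)-2,2-dimethyl-4H-1,3-dioxin-4-one, via acyl imidazole 17 (not isolated), via lithium dienolate 18 (not isolated)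
Conditions: 15, CDI (1.05 equiv), THF, rt, 2 h; added to 16 (3.5 equiv)/LiN(SiMe3)2 (3.5 equiv), THF, −78 °C, 1 h, → −40 °C; then sat. aq NH4Cl
Reagents that add atoms: 1,1'-carbonyldiimidazole O=C(n1ccnc1)n1ccnc1 (imidazolide of 17 only); lithium bis(trimethylsilyl)amide [Li+].C[Si](C)(C)[N-][Si](C)(C)C (lithium of 18 only)
Why: Crossed (vinylogous) Claisen condensation in which the dioxinone dienolate is C-acylated at its γ-carbon by the acyl imidazole, the excess dienolate absorbing the imidazole N–H and the acidic product, while the poorly electrophilic flavone is untouched at −78 °C.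

Step 10
Reactants: 19 keto-dioxinone
Product: 21 7-(benzyloxy)-2-{2,4-bis(benzyloxy)-6-[(4-hydroxy-2-oxo-2H-pyran-6-yl)methyl]phenyl}-5-methyl-4H-chromen-4-one, via acylketene 20 (not isolated)
Conditions: toluene (0.01 M), 110 °C, 1 h
Reagents that add atoms: none
Why: Thermal retro-hetero-Diels–Alder fragmentation of the dioxinone expels acetone, and the acylketene is trapped intramolecularly by the enol oxygen of the 1,3-diketone (lactonisation) to give the 4-hydroxy-2-pyranone under neutral conditions.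

Step 11
Reactants: 21 tris(benzyl ether) pyranone
Product: 22 7-hydroxy-2-{2,4-dihydroxy-6-[(4-hydroxy-2-oxo-2H-pyran-6-yl)methyl]phenyl}-5-methyl-4H-chromen-4-one (target)
Conditions: BCl3 (1 M in CH2Cl2, 8 equiv), pentamethylbenzene (10 equiv), CH2Cl2, −78 °C → −40 °C, 2 h; then H2O, 0 °C
Reagents that add atoms: none
Why: Lewis-acid debenzylation of aryl benzyl ethers with pentamethylbenzene as a non-basic benzyl-cation scavenger, which at low temperature spares the chromone and pyranone and prevents Friedel–Crafts C-benzylation of the electron-rich rings.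

## Compound list

1 | orcinol (5-methylbenzene-1,3-diol) | Cc1cc(O)cc(O)c1 | starting material
2 | 1-(2,4-dihydroxy-6-methylphenyl)ethan-1-iminium chloride | CC(=[NH2+])c1c(C)cc(O)cc1O.[Cl-] | intermediate (not isolated)
3 | 1-(2,4-dihydroxy-6-methylphenyl)ethan-1-one | CC(=O)c1c(C)cc(O)cc1O | intermediate
4 | 1-[4-(benzyloxy)-2-hydroxy-6-methylphenyl]ethan-1-one | CC(=O)c1c(C)cc(OCc2ccccc2)cc1O | intermediate
5 | methyl 2-(3,5-dihydroxyphenyl)acetate | COC(=O)Cc1cc(O)cc(O)c1 | starting material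
6 | methyl 2-[3,5-bis(benzyloxy)phenyl]acetate | COC(=O)Cc1cc(OCc2ccccc2)cc(OCc2ccccc2)c1 | intermediate
7 | {[2,4-bis(benzyloxy)-6-(2-methoxy-2-oxoethyl)phenyl]methylidene}dimethylazanium dichlorophosphate | COC(=O)Cc1cc(OCc2ccccc2)cc(OCc2ccccc2)c1C=[N+](C)C.[O-]P(=O)(Cl)Cl | intermediate (not isolated)
8 | methyl 2-[3,5-bis(benzyloxy)-2-formylphenyl]acetate | COC(=O)Cc1cc(OCc2ccccc2)cc(OCc2ccccc2)c1C=O | intermediate
9 | potassium 2-[3,5-bis(benzyloxy)-2-formylphenyl]acetate | [K+].[O-]C(=O)Cc1cc(OCc2ccccc2)cc(OCc2ccccc2)c1C=O | intermediate (not isolated)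
10 | dipotassium salt of 2-{3,5-bis(benzyloxy)-2-[1-hydroxy-3-(4-(benzyloxy)-6-methyl-2-oxidophenyl)-3-oxopropyl]phenyl}acetate (racemic aldol adduct) | [K+].[K+].Cc1cc(OCc2ccccc2)cc([O-])c1C(=O)CC(O)c1c(CC(=O)[O-])cc(OCc2ccccc2)cc1OCc1ccccc1 | intermediate (not isolated)
11 | 2-{3,5-bis(benzyloxy)-2-[(1E)-3-[4-(benzyloxy)-2-hydroxy-6-methylphenyl]-3-oxoprop-1-en-1-yl]phenyl}acetic acid | Cc1cc(OCc2ccccc2)cc(O)c1C(=O)/C=C/c1c(CC(=O)O)cc(OCc2ccccc2)cc1OCc1ccccc1 | intermediate
12 | methyl 2-{3,5-bis(benzyloxy)-2-[(1E)-3-[4-(benzyloxy)-2-hydroxy-6-methylphenyl]-3-oxoprop-1-en-1-yl]phenyl}acetate | Cc1cc(OCc2ccccc2)cc(O)c1C(=O)/C=C/c1c(CC(=O)OC)cc(OCc2ccccc2)cc1OCc1ccccc1 | intermediate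
13 | methyl 2-{3,5-bis(benzyloxy)-2-[7-(benzyloxy)-5-methyl-4-oxo-3,4-dihydro-2H-chromen-2-yl]phenyl}acetate (racemic flavanone) | Cc1cc(OCc2ccccc2)cc2OC(c3c(OCc4ccccc4)cc(OCc4ccccc4)cc3CC(=O)OC)CC(=O)c12 | intermediate (not isolated)
14 | methyl 2-{3,5-bis(benzyloxy)-2-[7-(benzyloxy)-5-methyl-4-oxo-4H-chromen-2-yl]phenyl}acetate | Cc1cc(OCc2ccccc2)cc2oc(-c3c(OCc4ccccc4)cc(OCc4ccccc4)cc3CC(=O)OC)cc(=O)c12 | intermediate
15 | 2-{3,5-bis(benzyloxy)-2-[7-(benzyloxy)-5-methyl-4-oxo-4H-chromen-2-yl]phenyl}acetic acid | Cc1cc(OCc2ccccc2)cc2oc(-c3c(OCc4ccccc4)cc(OCc4ccccc4)cc3CC(=O)O)cc(=O)c12 | intermediate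
16 | 2,2,6-trimethyl-4H-1,3-dioxin-4-one | CC1=CC(=O)OC(C)(C)O1 | starting material
17 | 7-(benzyloxy)-2-{2,4-bis(benzyloxy)-6-[2-(1H-imidazol-1-yl)-2-oxoethyl]phenyl}-5-methyl-4H-chromen-4-one | Cc1cc(OCc2ccccc2)cc2oc(-c3c(OCc4ccccc4)cc(OCc4ccccc4)cc3CC(=O)n3ccnc3)cc(=O)c12 | intermediate (not isolated)
18 | lithium 2,2-dimethyl-6-methylidene-6H-1,3-dioxin-4-olate | [Li+].[O-]C1=CC(=C)OC(C)(C)O1 | intermediate (not isolated)
19 | 6-(3-{3,5-bis(benzyloxy)-2-[7-(benzyloxy)-5-methyl-4-oxo-4H-chromen-2-yl]phenyl}-2-oxopropyl)-2,2-dimethyl-4H-1,3-dioxin-4-one | Cc1cc(OCc2ccccc2)cc2oc(-c3c(OCc4ccccc4)cc(OCc4ccccc4)cc3CC(=O)CC3=CC(=O)OC(C)(C)O3)cc(=O)c12 | intermediate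
20 | 6-{3,5-bis(benzyloxy)-2-[7-(benzyloxy)-5-methyl-4-oxo-4H-chromen-2-yl]phenyl}hex-1-ene-1,3,5-trione (acylketene) | Cc1cc(OCc2ccccc2)cc2oc(-c3c(OCc4ccccc4)cc(OCc4ccccc4)cc3CC(=O)CC(=O)C=C=O)cc(=O)c12 | intermediate (not isolated)
21 | 7-(benzyloxy)-2-{2,4-bis(benzyloxy)-6-[(4-hydroxy-2-oxo-2H-pyran-6-yl)methyl]phenyl}-5-methyl-4H-chromen-4-one | Cc1cc(OCc2ccccc2)cc2oc(-c3c(OCc4ccccc4)cc(OCc4ccccc4)cc3Cc3cc(O)cc(=O)o3)cc(=O)c12 | intermediate
22 | 7-hydroxy-2-{2,4-dihydroxy-6-[(4-hydroxy-2-oxo-2H-pyran-6-yl)methyl]phenyl}-5-methyl-4H-chromen-4-one | Cc1cc(O)cc2oc(-c3c(O)cc(O)cc3Cc3cc(O)cc(=O)o3)cc(=O)c12 | target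

## Step count and risks

Total steps: 11. Longest linear sequence: 9 steps (steps 3–11 from 5, or equally steps 1, 2 and 5–11 from 1).

**Step 9 (Claisen condensation with the dienolate) is the most likely to fail.** The basic dienolate may simply enolise the arylacetyl imidazole, returning 15, or attack the chromone. The fallback builds the chain without strong base and sets out from 15. Oxalyl chloride and catalytic DMF in CH2Cl2 give {3,5-bis(benzyloxy)-2-[7-(benzyloxy)-5-methyl-4-oxo-4H-chromen-2-yl]phenyl}acetyl chloride F3. This is treated at −78 °C → rt with 1-methoxy-1,3-bis(trimethylsilyloxy)buta-1,3-diene, the bis-silyl enol ether of methyl acetoacetate, in a Mukaiyama-type Claisen acylation. Aqueous work-up gives methyl 6-{3,5-bis(benzyloxy)-2-[7-(benzyloxy)-5-methyl-4-oxo-4H-chromen-2-yl]phenyl}-3,5-dioxohexanoate F4. DBU in toluene at 60 °C lactonises it with loss of methanol to pyranone 21, so 19 and 20 are bypassed and the route resumes at step 11.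

**Step 5 (Claisen–Schmidt aldol) may stall on the hindered, electron-rich aldehyde.** The fallback makes the same bond as a directed lithium aldol and sets out from 4 and 8. Ketone 4 is treated with LiN(SiMe3)2 (2.2 equiv, THF, −78 °C) to give dilithium 1-[4-(benzyloxy)-6-methyl-2-oxidophenyl]ethen-1-olate F1. This adds to ester aldehyde 8 at −78 °C faster than it deprotonates the arylacetate. On warming to room temperature the adduct closes onto the neighbouring methyl ester and is isolated as racemic 6,8-bis(benzyloxy)-1-{2-[4-(benzyloxy)-2-hydroxy-6-methylphenyl]-2-oxoethyl}isochroman-3-one F2. DBU in CH2Cl2 opens this β-acyloxy ketone by E1cB elimination, and acidification gives E-chalcone acid 11, where the route resumes at step 6.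

**Step 11 (global debenzylation) may give incomplete cleavage or C-benzylated by-products.** The fallback sets out from 21 and uses hydrogenolysis instead of Lewis-acid cleavage: H2 (1 atm), Pd/C (10 wt % palladium on carbon), EtOAc/MeOH, rt, stopped after three equivalents of hydrogen so that the pyranone and chromone double bonds are not reduced. This gives target 22 directly and makes no new compound (none F0).

Further compounds
F1 | step 5 | dilithium 1-[4-(benzyloxy)-6-methyl-2-oxidophenyl]ethen-1-olate | [Li+].[Li+].C=C([O-])c1c(C)cc(OCc2ccccc2)cc1[O-]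
F2 | step 5 | 6,8-bis(benzyloxy)-1-{2-[4-(benzyloxy)-2-hydroxy-6-methylphenyl]-2-oxoethyl}isochroman-3-one (racemic) | O=C1Cc2cc(OCc3ccccc3)cc(OCc3ccccc3)c2C(CC(=O)c2c(C)cc(OCc3ccccc3)cc2O)O1
F3 | step 9 | {3,5-bis(benzyloxy)-2-[7-(benzyloxy)-5-methyl-4-oxo-4H-chromen-2-yl]phenyl}acetyl chloride | Cc1cc(OCc2ccccc2)cc2oc(-c3c(OCc4ccccc4)cc(OCc4ccccc4)cc3CC(=O)Cl)cc(=O)c12
F4 | step 9 | methyl 6-{3,5-bis(benzyloxy)-2-[7-(benzyloxy)-5-methyl-4-oxo-4H-chromen-2-yl]phenyl}-3,5-dioxohexanoate | Cc1cc(OCc2ccccc2)cc2oc(-c3c(OCc4ccccc4)cc(OCc4ccccc4)cc3CC(=O)CC(=O)CC(=O)OC)cc(=O)c12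
F0 | step 11 | none | none
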